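Numbering: ring A (five-membered) is C1(CH3)–C2–C3–C4(OH, iPr)–C5(H). Ring B (seven-membered) is C1–C5–C6(OCOAr)–C7–C8(OH, CH3)–C9=C10.
Retrosynthetic cuts, in order: O6–acyl; C4–isopropyl; C6–O together with C5–H (back to a C5=C6 enone); C7–C8 (retro-Cope, which re-forms C5–C10); C5–C1 and C5–C10 (retro-cyclopropanation). This leads to an achiral, acyclic vinyl diazo ketone.
Enabling feature: in ring B the C9=C10 alkene and the latent C5=C6 alkene flank quaternary C1. Ring B is therefore a cyclohepta-1,4-diene with C7–C8 opposite C1, the retron of a cis-divinylcyclopropane (C1, C5, C10). C4, kept as a ketone, stabilises the diazo carbon C5 and tethers it to C1 through C2–C3.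
Forward: the C12 chain is joined from methacrolein, propargyl bromide, an orthoacetate and an allyl Grignard reagent. One rhodium-catalysed event then closes ring A with a temporary three-membered ring and expands that ring to ring B. The isopropyl and aroyl groups come last.
Stereochemistry: C1 comes from the chiral catalyst and C8 from the Z enol ether geometry through the boat transition state. C6, C5 and C4 are relayed from these two by substrate control (open-face borylation, equilibration to the cis fusion, convex-face Grignard addition).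

Key step: step 7

Assumption: the sense of induction of Rh2(S-PTAD)4 on this new diazo ketone cannot be read from related cases. The S ligand series is written, and the R series is taken if 13 proves antipodal.

Step 1
Reactants: 1 methacrolein; 2 propargyl bromide
Product: 3 (±)-2-methylhex-1-en-5-yn-3-ol
Conditions: Zn dust, THF/sat. aq. NH4Cl, 0 °C to rt
Reagents that add atoms: none
Why: Barbier-type propargylation of the aldehyde should give the homopropargylic alcohol by 1,2-addition; the carbinol centre is racemic and is erased in step 2.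

Step 2
Reactants: 3 (±)-2-methylhex-1-en-5-yn-3-ol; 4 triethyl orthoacetate
Product: 6 ethyl (E)-4-methyloct-4-en-7-ynoate, via mixed ketene acetal 5 (not isolated)
Conditions: EtCO2H (cat.), excess 4, 140 °C, EtOH distilled off
Reagents that add atoms: none
Why: Johnson–Claisen rearrangement through a chair with the propargyl group equatorial should give the E trisubstituted C1=C10 alkene, the geometry that later places the two vinyl arms cis on the cyclopropane.

Step 3
Reactants: 6 ethyl (E)-4-methyloct-4-en-7-ynoate
Product: 7 ethyl (E)-4-methyl-7-oxooct-4-enoate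
Conditions: Ph3PAuNTf2 (2 mol %), H2O (3 equiv), 1,4-dioxane, 60 °C
Reagents that add atoms: water, O
Why: Gold-catalysed Markovnikov hydration of the terminal alkyne should give the methyl ketone (C8) under near-neutral conditions that leave the β,γ-alkene in place.

Step 4
Reactants: 7 ethyl (E)-4-methyl-7-oxooct-4-enoate
Product: 8 ethyl (4E,6Z)-7-(tert-butyldimethylsilyloxy)-4-methylocta-4,6-dienoate
Conditions: TBSOTf (1.2 equiv), Et3N (2 equiv), CH2Cl2, −78 to 0 °C
Reagents that add atoms: tert-butyldimethylsilyl triflate, CC(C)(C)[Si](C)(C)OS(=O)(=O)C(F)(F)F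
Why: Soft enolisation should remove the doubly activated C9–H rather than a methyl proton and give the conjugated silyl dienol ether with Z geometry (oxygen cis to C10), because this enolisation type places the chain trans to the methyl group; this geometry later encodes C8.

Step 5
Reactants: 8 ethyl (4E,6Z)-7-(tert-butyldimethylsilyloxy)-4-methylocta-4,6-dienoate
Product: 10 (7E,9Z)-10-(tert-butyldimethylsilyloxy)-7-methylundeca-1,7,9-trien-4-one, via Weinreb amide 9 (not isolated)
Conditions: MeNH(OMe)·HCl (1.5 equiv), iPrMgCl (3 equiv), THF, −20 °C; then allylMgBr (2 equiv), 0 °C; then H2O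
Reagents that add atoms: N,O-dimethylhydroxylamine hydrochloride, CNOC.Cl; allylmagnesium bromide, C=CC[Mg]Br
Why: Weinreb ketone synthesis in one flask: the magnesium amide turns the ester into 9, whose chelated adduct with the allyl Grignard reagent stops at the ketone stage; no stereocentre is formed.

Step 6
Reactants: 10 (7E,9Z)-10-(tert-butyldimethylsilyloxy)-7-methylundeca-1,7,9-trien-4-one
Product: 11 (7E,9Z)-3-diazo-10-(tert-butyldimethylsilyloxy)-7-methylundeca-1,7,9-trien-4-one
Conditions: 4-acetamidobenzenesulfonyl azide (1.3 equiv), DBU (1.5 equiv), MeCN, 0 °C; cold filtration through silica, used at once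
Reagents that add atoms: 4-acetamidobenzenesulfonyl azide, CC(=O)Nc1ccc(cc1)S(=O)(=O)N=[N+]=[N-]
Why: Regitz-type diazo transfer to the dienolate of the β,γ-unsaturated ketone (also reached from any conjugated isomer) is the standard entry to vinyl diazo carbonyl compounds, and 11 is used at once because it can electrocyclise to a pyrazole.

Step 7
Reactants: 11 (7E,9Z)-3-diazo-10-(tert-butyldimethylsilyloxy)-7-methylundeca-1,7,9-trien-4-one
Product: 13 (3aS,6R)-6-(tert-butyldimethylsilyloxy)-3a,6-dimethyl-3,3a,6,7-tetrahydroazulen-1(2H)-one, via cis-divinylcyclopropane 12 (not isolated)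
Conditions: Rh2(S-PTAD)4 (1 mol %), pentane, slow addition of 11, −40 °C to rt; then toluene, 80 °C
Reagents that add atoms: none
Why: Loss of N2 gives a rhodium vinylcarbenoid that adds to the proximal C1=C10 alkene in an intramolecular (2+1) event, closing ring A as the bicyclo[3.1.0]hexan-2-one 12; the closest known type is the tandem cyclopropanation/Cope rearrangement of vinyl diazo carbonyl compounds with tethered dienes, a formal (4+3) cycloaddition. Because the alkene is E, the enol ether arm on C10 is exo and cis to the vinyl group on C5, so 12 is a cis-divinylcyclopropane that undergoes a [3,3]-sigmatropic shift through the endo boat, breaking C5–C10 and forming C7–C8, so that ring B is closed by expansion of the three-membered ring. C1 (with the transient C5 and C10) is set by the enantioface choice of the chiral carboxylate ligands, and C8 is set stereospecifically by the Z enol ether, whose inner oxygen is delivered to the ring face that carries the C1 methyl. Chemoselectivity for C1=C10 over the more electron-rich C8=C9 bond is secured by the two-carbon tether (five- against seven-membered closure) and by vinylogous donation from the silyloxy group, which makes C1 the nucleophilic diene terminus. The ketone on C5 and the silyloxy donor on the C10 arm polarise the breaking bond and should offset the steric cost of the syn methyl and the inner oxygen in the boat. The cis C9=C10 alkene follows necessarily from the boat geometry.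

Step 8
Reactants: 13 (3aS,6R)-6-(tert-butyldimethylsilyloxy)-3a,6-dimethyl-3,3a,6,7-tetrahydroazulen-1(2H)-one
Product: 15 (3aS,6R,8S,8aS)-6-(tert-butyldimethylsilyloxy)-8-hydroxy-3a,6-dimethyl-3,3a,6,7,8,8a-hexahydroazulen-1(2H)-one, via beta-boryl ketone 14 (not isolated)
Conditions: CuCl (5 mol %), Xantphos (5 mol %), NaOtBu (15 mol %), B2pin2 (1.2 equiv), MeOH (2 equiv), THF, rt; then 30 % H2O2, pH 7 phosphate buffer, 0 °C
Reagents that add atoms: bis(pinacolato)diboron, CC1(C)OB(OC1(C)C)B1OC(C)(C)C(C)(C)O1; hydrogen peroxide, OO
Why: Copper-catalysed conjugate borylation and oxidation with retention: the rigid roof-shaped cyclohepta-1,4-diene turns the inner faces of its two alkenes towards each other and exposes only the outer (α) face, which carries the C1 methyl and the C8 silyloxy group, so boron and then oxygen should enter C6 from α, while C5, α to the ketone, is equilibrated by the alkoxide present to the cis fusion (H5 α), which keeps C6 away from the angular methyl.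

Step 9
Reactants: 15 (3aS,6R,8S,8aS)-6-(tert-butyldimethylsilyloxy)-8-hydroxy-3a,6-dimethyl-3,3a,6,7,8,8a-hexahydroazulen-1(2H)-one
Product: 16 (3R,3aS,4S,6R,8aS)-6-(tert-butyldimethylsilyloxy)-6,8a-dimethyl-3-(propan-2-yl)-1,2,3,3a,4,5,6,8a-octahydroazulene-3,4-diol
Conditions: iPrMgCl (3 equiv), LaCl3·2LiCl (1 equiv), THF, −40 to 0 °C; then H2O
Reagents that add atoms: isopropylmagnesium chloride, CC(C)[Mg]Cl
Why: Lanthanum-promoted Grignard 1,2-addition, a type made for enolisable cyclopentanones and secondary Grignard reagents: the first equivalent forms the C6 alkoxide, and the nucleophile should attack C4 from the convex α face of the cis-fused bicycle, anti to the C5–C6 bond, placing isopropyl α and hydroxyl β.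

Step 10
Reactants: 16 (3R,3aS,4S,6R,8aS)-6-(tert-butyldimethylsilyloxy)-6,8a-dimethyl-3-(propan-2-yl)-1,2,3,3a,4,5,6,8a-octahydroazulene-3,4-diol; 17 4-(tert-butyldimethylsilyloxy)benzoic acid
Product: 18 (3R,3aS,4S,6R,8aS)-6-(tert-butyldimethylsilyloxy)-3-hydroxy-6,8a-dimethyl-3-(propan-2-yl)-1,2,3,3a,4,5,6,8a-octahydroazulen-4-yl 4-(tert-butyldimethylsilyloxy)benzoate
Conditions: DCC (1.5 equiv), DMAP (0.3 equiv), CH2Cl2, rt
Reagents that add atoms: none
Why: Steglich esterification acylates only the secondary C6 hydroxyl, because the tertiary C4 hydroxyl is inert here, and C6 keeps its configuration since its C–O bond is not touched.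

Step 11
Reactants: 18 (3R,3aS,4S,6R,8aS)-6-(tert-butyldimethylsilyloxy)-3-hydroxy-6,8a-dimethyl-3-(propan-2-yl)-1,2,3,3a,4,5,6,8a-octahydroazulen-4-yl 4-(tert-butyldimethylsilyloxy)benzoate
Product: 19 (3R,3aS,4S,6R,8aS)-3,6-dihydroxy-6,8a-dimethyl-3-(propan-2-yl)-1,2,3,3a,4,5,6,8a-octahydroazulen-4-yl 4-hydroxybenzoate (target)
Conditions: TBAF (4 equiv), THF, 0 to 40 °C; then H2O
Reagents that add atoms: none
Why: Fluoride cleavage of the aryl and the tertiary allylic silyl ethers under non-acidic conditions avoids ionisation of the C8–O bond and leaves the ester and all five stereocentres untouched.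

Compound list
1 | methacrolein | C=C(C)C=O | starting material
2 | propargyl bromide | C#CCBr | starting material
3 | (±)-2-methylhex-1-en-5-yn-3-ol | C=C(C)C(O)CC#C | intermediate
4 | triethyl orthoacetate | CC(OCC)(OCC)OCC | starting material
5 | mixed ketene acetal, 1-ethoxyethenyl ether of 3 | C=C(OCC)OC(CC#C)C(C)=C | intermediate
6 | ethyl (E)-4-methyloct-4-en-7-ynoate | CCOC(=O)CC/C(C)=C/CC#C | intermediate
7 | ethyl (E)-4-methyl-7-oxooct-4-enoate | CCOC(=O)CC/C(C)=C/CC(C)=O | intermediate
8 | ethyl (4E,6Z)-7-(tert-butyldimethylsilyloxy)-4-methylocta-4,6-dienoate | CCOC(=O)CC/C(C)=C/C=C(\O[Si](C)(C)C(C)(C)C)C | intermediate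
9 | (4E,6Z)-7-(tert-butyldimethylsilyloxy)-N-methoxy-N,4-dimethylocta-4,6-dienamide | CON(C)C(=O)CC/C(C)=C/C=C(\O[Si](C)(C)C(C)(C)C)C | intermediate
10 | (7E,9Z)-10-(tert-butyldimethylsilyloxy)-7-methylundeca-1,7,9-trien-4-one | C=CCC(=O)CC/C(C)=C/C=C(\O[Si](C)(C)C(C)(C)C)C | intermediate
11 | (7E,9Z)-3-diazo-10-(tert-butyldimethylsilyloxy)-7-methylundeca-1,7,9-trien-4-one | C=CC(=[N+]=[N-])C(=O)CC/C(C)=C/C=C(\O[Si](C)(C)C(C)(C)C)C | intermediate
12 | (1R,5S,6S)-1-ethenyl-5-methyl-6-[(1Z)-2-(tert-butyldimethylsilyloxy)prop-1-enyl]bicyclo[3.1.0]hexan-2-one (C6 arm exo, cis to vinyl and methyl) | O=C1CC[C@@]2(C)[C@H](/C=C(\O[Si](C)(C)C(C)(C)C)C)[C@@]12C=C | intermediate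
13 | (3aS,6R)-6-(tert-butyldimethylsilyloxy)-3a,6-dimethyl-3,3a,6,7-tetrahydroazulen-1(2H)-one | O=C1CC[C@@]2(C)C=C[C@](C)(O[Si](C)(C)C(C)(C)C)CC=C12 | intermediate
14 | C8 pinacol boronate corresponding to 15 (boron in place of the hydroxyl oxygen, same spatial arrangement) | O=C1CC[C@@]2(C)C=C[C@](C)(O[Si](C)(C)C(C)(C)C)C[C@H](B3OC(C)(C)C(C)(C)O3)[C@@H]12 | intermediate
15 | (3aS,6R,8S,8aS)-6-(tert-butyldimethylsilyloxy)-8-hydroxy-3a,6-dimethyl-3,3a,6,7,8,8a-hexahydroazulen-1(2H)-one | O=C1CC[C@@]2(C)C=C[C@](C)(O[Si](C)(C)C(C)(C)C)C[C@H](O)[C@@H]12 | intermediate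
16 | (3R,3aS,4S,6R,8aS)-6-(tert-butyldimethylsilyloxy)-6,8a-dimethyl-3-(propan-2-yl)-1,2,3,3a,4,5,6,8a-octahydroazulene-3,4-diol | CC(C)[C@]1(O)CC[C@@]2(C)C=C[C@](C)(O[Si](C)(C)C(C)(C)C)C[C@H](O)[C@@H]12 | intermediate
17 | 4-(tert-butyldimethylsilyloxy)benzoic acid | O=C(O)c1ccc(O[Si](C)(C)C(C)(C)C)cc1 | starting material
18 | bis-silyl ether of the target (O8 and phenol) | CC(C)[C@]1(O)CC[C@@]2(C)C=C[C@](C)(O[Si](C)(C)C(C)(C)C)C[C@H](OC(=O)c3ccc(O[Si](C)(C)C(C)(C)C)cc3)[C@@H]12 | intermediate
19 | (3R,3aS,4S,6R,8aS)-3,6-dihydroxy-6,8a-dimethyl-3-(propan-2-yl)-1,2,3,3a,4,5,6,8a-octahydroazulen-4-yl 4-hydroxybenzoate | CC(C)[C@]1(O)CC[C@@]2(C)C=C[C@](C)(O)C[C@H](OC(=O)c3ccc(O)cc3)[C@@H]12 | target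

Total step count: 11. Longest linear sequence: 11 (steps 1 to 11; 17 enters in step 10).

Steps most likely to fail

Step 7. The boat transition state must bring the inner silyloxy group on C8 and the terminus C7 over the methyl group on C1. The sigmatropic shift may therefore become slower than a homo-1,5-hydrogen shift from that methyl group. Enantioface control is also untested for a ketone tether. The fallback sets out from 12, which is then isolated after the rhodium stage at room temperature, and returns at 13. The concerted shift is replaced by a stepwise ionic ring expansion.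
- Catalytic TBSOTf (CH2Cl2, −78 °C) silylates the ketone oxygen and breaks the donor–acceptor bond C5–C10 heterolytically, as in Lewis-acid openings of donor–acceptor cyclopropanes.
- The terminus C7 of the resulting silyl dienol ether closes on the silyloxocarbenium carbon C8 in an intramolecular vinylogous Mukaiyama aldol addition.
- The silyl cation is then released again. This path makes no new isolable compound (F0).

Step 8. Borylcupration may be too slow at a β-carbon next to the neopentyl-like C7–C8 unit, and protonation of the enolate may stop at the trans-fused epimer. The fallback sets out from 13 and returns at 15. Weitz–Scheffer epoxidation (H2O2, NaOH, MeOH, 0 °C) from the same open face should give the α-face 8,8a-epoxy ketone F1. Its Cα–O bond is then cleaved reductively with SmI2 (THF/MeOH, −78 °C). This keeps the C6–O bond and passes through an enolate that is protonated and equilibrated at C5.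

Step 9. Enolisation of the ketone, β-elimination of the C6 oxygen back to the enone, or hydride transfer from the secondary Grignard reagent may outrun addition. The fallback sets out from 15 and returns at 16. The smaller sp2 nucleophile without β-hydrogen, isopropenylmagnesium bromide with LaCl3·2LiCl, is added from the same convex face to give the isopropenyl carbinol F2. Its 1,1-disubstituted alkene is then hydrogenated selectively (H2, RhCl(PPh3)3, benzene, rt) in the presence of the C9=C10 alkene, which is flanked by two fully substituted carbons.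

Further compounds
F0 | step 7 | none | none
F1 | step 8 | 8,8a-epoxy-6-(tert-butyldimethylsilyloxy)-3a,6-dimethyl-octahydroazulen-1-one, oxirane oxygen on the face of the C3a methyl | O=C1CC[C@@]2(C)C=C[C@](C)(O[Si](C)(C)C(C)(C)C)C[C@@H]3O[C@]123
F2 | step 9 | isopropenyl analogue of 16 (prop-1-en-2-yl in place of propan-2-yl, same spatial arrangement) | C=C(C)[C@]1(O)CC[C@@]2(C)C=C[C@](C)(O[Si](C)(C)C(C)(C)C)C[C@H](O)[C@@H]12
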